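The south-east flask is slow at making chains, and that slowness does not follow its charge.

| setting | west | south-east | flask |
|---|---|---|---|
| Ja | 1 M | 0.67 M | 1.0 M |
| Jc | 0.5 mol% | 0.5 mol% | 0.5 mol% |
| Je | 3.7 mM | 3.7 mM | 3.7 mM |
| remark | the very flask that is asked about, followed so far | run made earlier |  |
| time |  |  | 3.0 min |

- west (time / s: Jb / %, Ja / %): 10.0: 3.0, 89.9; 12.0: 4.6, 90.6; 15.0: 6.8, 87.2; 20.0: 8.9, 80.4
- south-east (time / min: Jb / %, Ja / %): 0.417: 2.5, 82.2; 0.833: 6.0, 71.6; 1.33: 9.4, 56.2; 1.50: 8.4, 53.4; 2.00: 10.4, 43.0; 2.50: 13.8, 34.3; 3.00: 14.2, 28.0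

(scatter of a reading: 1 percentage point)

1. average number of monomer units in a chain (chains begun, living or dead) at 3.0 min
2. part of the Ja that has reacted at 3.0 min

- the average divides the monomer in chains by the number of chains begun, living and dead together
- what was read earlier has a scatter of 1 percentage point, one standard deviation
- the earlier runs do not show the number of chains; that part of a forecast is a guess

Take Jb gained per second, divided by the mean Ja present. This gain rate reads 0.00693 s⁻¹ in the west flask and 0.00137 s⁻¹ in the south-east flask.

One chemist holds that Je is a bystander and each Jc begins a chain, which gives 5.00 mM of chains in the west flask. She points to the overall first-order constants, 0.0109 s⁻¹ for the west flask and 0.00707 s⁻¹ for the south-east flask, whose ratio of 1.54 matches the Jc ratio of 1.49.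

The other answers that the gain rates differ by a reading of 5.06, more than the Jc ratio. He holds that Je destroys Jc one to one, with Je the limiting reagent of that pair in the west flask. His quantity is Jc charged minus Je charged, 1.30 mM in the west flask, the free charge. In the south-east flask it is negative, −0.350 mM.

I side with him. The south-east loss that is not Jb reads 0.00570 s⁻¹. Adding the west gain gives 0.0126 s⁻¹, so I reckon 89.7% reacted by 3.0 min. Dividing the Jb this implies by the free charge gives my estimate of dp, 379.

The forecast takes her side, “each Jc starts one chain”, with dp 76 and 84% reacted.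

The flask gives dp 648 and 96.4% reacted, and the dp stands above my estimate. At 3.00 min, Jd stands at 9.52 × 10⁻⁴ M, below the free charge.

    Ja + Jc → Jd + Jb (k = 0.0223 M⁻¹ s⁻¹)
    Ja + Jd → Jb + Jd, rate k2*[Jd]*[Ja] (k = 16.2 M⁻¹ s⁻¹)
    Jc + Je → Jg (k = 331 M⁻¹ s⁻¹)
    Ja + Jc → Jh (k = 0.00170 M⁻¹ s⁻¹)
    Ja → Jf (k = 0.00569 s⁻¹)

With 0.3 mol% of Jc, the free charge is −0.700 mM, which leaves 18.9% of the Je by reckoning, and that neighbouring flask shows Jc at 0%, Je at 21.9% and dp 1590.

Readings and results are calculated with made-up constants; scatter was added.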